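The alpha run at 60 °C held 20.6% side product at 0.667 h. The rate had already slowed a little by then, so you correct that reading for the losses of starting material and second reagent at its midpoint, taking one of each per step, and get 2.53 h. This opening time is the time in which the opening rate would turn the whole starting material into side product.

| setting | epsilon | alpha | beta | north-west | south | south-west | north | north-east |
|---|---|---|---|---|---|---|---|---|
| starting material | 0.091 M | 0.091 M | 0.091 M | 0.091 M | 0.091 M | 0.091 M | 0.091 M | 0.091 M |
| partner | 0.0455 M | 0.023 M | 0.034 M | 0.0455 M | 0.0455 M (fed, over 3.0 h) | 0.0455 M | 0.0455 M | 0.0455 M |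
| second reagent | 0.0728 M | 0.0728 M | 0.0728 M | 0.0728 M (fed, over 3.0 h) | 0.0728 M | 0.0728 M (in portions, 3, over 3.0 h) | 0.0728 M | 0.0728 M (fed, over 3.0 h) |
| temperature | 45 °C | 60 °C | 45 °C |  | 60 °C | 60 °C |  | 60 °C |
| remark | run made earlier | run made earlier | run made earlier | the addition at 20 °C, then warmed to 60 °C; the feed brings no volume worth counting | all else is in the flask from the start; the feed brings no volume worth counting | first portion at the start, last at 3.0 h | everything together at the start at 20 °C, warmed to 60 °C at 3.0 h | all else is in the flask from the start; the feed brings no volume worth counting |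
| time |  |  |  | 15 h | 15 h | 15 h | 15 h | 15 h |

| run | time / h | side product / % | target / % |
|---|---|---|---|
| epsilon | 3.00 | 30.2 | 0 |
| epsilon | 5.00 | 39.2 | 1.2 |
| epsilon | 8.00 | 46.8 | 1.6 |
| epsilon | 10.0 | 50.7 | 1.2 |
| epsilon | 12.0 | 53.7 | 0 |
| epsilon | 15.0 | 55.8 | 1.4 |
| epsilon | 20.0 | 58.6 | 2.1 |
| alpha | 0.667 | 20.6 | 0 |
| alpha | 1.00 | 28.0 | 0 |
| alpha | 1.50 | 34.9 | 0 |
| alpha | 2.50 | 43.7 | 0.8 |
| alpha | 4.00 | 51.7 | 0.7 |
| alpha | 6.00 | 57.8 | 0.4 |
| alpha | 10.0 | 61.6 | 0.9 |
| beta | 1.33 | 18.7 | 0 |
| beta | 2.00 | 23.6 | 0.2 |
| beta | 3.00 | 31.1 | 0.4 |
| beta | 5.00 | 39.7 | 0 |
| beta | 8.00 | 49.2 | 0.4 |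
| beta | 12.0 | 54.4 | 0.5 |
| beta | 20.0 | 60.7 | 0.1 |

(each reading ± 0.5 percentage points)

- the flask that comes out highest in amount of side product, in percent of the starting material charged, or "all alike" when all lie within 1.5 percentage points (north-west / south / south-west / north / north-east / all alike)
- side product at the end, in percent of the starting material charged, north-west
- side product at the end, in percent of the starting material charged, south
- side product at the end, in percent of the starting material charged, south-west
- side product at the end, in percent of the starting material charged, north
- side product at the end, in percent of the starting material charged, north-east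



Late in alpha, at 59.7% side product, the loss of starting material should slow the rate to 40.3% of its opening value and the loss of second reagent to 25.4%, together to 10.2%. But the last two readings show 2.40% of the opening rate, lower by a factor of about 4.25. So I reckon that another step is taking one of the two, and the curve will stop short of the 80.0% that the second reagent charge allows. Partner is my candidate, since epsilon, with more of it, stands 2.1 percentage points lower than beta at 20.0 h.

The feed of 3.0 h is longer than the opening time, so much side product forms while the feed runs. At mid-feed in north-east, half the second reagent charge has gone in, so the side product rate is held down while partner, in the flask from the start, can take starting material. Feeding partner does the reverse. My reckoning therefore puts south highest and north-east and south-west lowest. The forecast differs, holding “so it is zero order in partner and feeding partner changes nothing”, and it gives north-east highest at 68%, then south-west 66%, south 64%, north-west 63% and north 63%.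

The simulation gives south highest at 62.7%, then north 59.0%, north-west 58.4%, south-west 55.5% and north-east 55.3%.

    starting material + partner → intermediate (k = 0.0630 M⁻¹ min⁻¹, Ea = 67.0 kJ mol⁻¹)
    second reagent + intermediate → target (k = 0.0110 M⁻¹ min⁻¹, Ea = 76.0 kJ mol⁻¹)
    starting material + second reagent → side product (k = 0.100 M⁻¹ min⁻¹, Ea = 54.0 kJ mol⁻¹)
    2 second reagent → self-condensation product (k = 0.0110 M⁻¹ min⁻¹, Ea = 80.0 kJ mol⁻¹)
    (constants at 60 °C)

Over the first 3.0 h of north-east, second reagent stood on average at 0.0246 M, and since the side product rate goes with second reagent, the opening time at that mean stretches to 7.48 h, longer than the feed. The same scaling gives 10.2 h for the neighbour of north-east whose second reagent charge is 0.018 M, and that neighbour ends at 17.9% side product.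

The data stem from a simulated flask on assumed constants; noise was put on by code.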